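**Retrosynthetic overview**

1. Target ⇐ acetylation of the C2,C9-diol; C2 alcohol ⇐ reagent-controlled reduction of a C2 ketone; ten-membered ring closed last at C3–C4 by intramolecular alkylation of a methyl ketone enolate with a (Z)-allylic bromide.
2. Ring A (6-hydroxy-6-methylcyclohex-2-enone) ⇐ one-carbon ring expansion of a cyclopentanone: β-oxido carbenoid 1,2-shift of C10, with the ring-enlarged enolate hydroxylated in the same flask (key step). The five-membered ketone is what lets C10 be introduced as an enolate carbon.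
3. γ-Lactone with C7/C8 ⇐ hydroxyl-directed epoxidation of an (E)-allylic alcohol, then opening of the vinyl epoxide by the pendant ester with inversion at C7; Me-18 by lactone enolate methylation.
4. C1/C10/C9 ⇐ three-component union: asymmetric conjugate addition of a silylvinyl alane to 3-methylcyclopent-2-enone, aldol trapping with a (2E,4Z)-dienal built from 4-methylfuran-2(5H)-one (Z olefin) and maleic anhydride (C8, C9, C17, C19).
5. Order of ring formation: cyclopentanone (bought) → γ-lactone → ring A (five to six) → ten-membered ring.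

Assumption: atom labels follow briarane numbering (C1 quaternary with Me-15; C2, C9 acetoxy carbons; C5(Me-16)=C6; C7 lactone O-carbon; C8, C11 carbinols; C12 ketone; C13=C14; C17 with Me-18; C19 lactone carbonyl), and all numbered starting materials are taken as commercial.

**Route**

Step 1
Reactants: 1 4-methylfuran-2(5H)-one
Product: 3 (2Z)-4-[(tert-butyldimethylsilyl)oxy]-N-methoxy-N,3-dimethylbut-2-enamide, via magnesium alkoxide of the hydroxy Weinreb amide 2 (not isolated)
Conditions: MeNHOMe·HCl, iPrMgCl, THF, −20 °C; then TBSCl, imidazole, 0 to 23 °C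
Reagents that add atoms: N,O-dimethylhydroxylamine hydrochloride CNOC.Cl; tert-butyldimethylsilyl chloride CC(C)(C)[Si](C)(C)Cl
Why: Weinreb aminolysis opens the butenolide without touching the ring-locked Z olefin, and immediate silylation of the alkoxide prevents relactonisation.

Step 2
Reactants: 3 (2Z)-4-[(tert-butyldimethylsilyl)oxy]-N-methoxy-N,3-dimethylbut-2-enamide
Product: 4 (2Z)-4-[(tert-butyldimethylsilyl)oxy]-3-methylbut-2-enal
Conditions: iBu2AlH, THF, −78 °C
Reagents that add atoms: none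
Why: Weinreb amide reduction stops at the aldehyde through the stable chelated tetrahedral intermediate, with the Z geometry retained at low temperature.

Step 3
Reactants: 4 (2Z)-4-[(tert-butyldimethylsilyl)oxy]-3-methylbut-2-enal; 5 maleic anhydride
Product: 8 (2E,4Z)-2-[2-(tert-butoxy)-2-oxoethyl]-6-[(tert-butyldimethylsilyl)oxy]-5-methylhexa-2,4-dienoic acid, via phosphorus ylide 6 (not isolated), via alkylidene anhydride 7 (not isolated)
Conditions: PPh3, 5, THF, 23 °C; then 4, 23 to 50 °C; then tBuOH, DMAP, 50 °C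
Reagents that add atoms: tert-butanol CC(C)(C)O
Why: Wittig olefination with the anhydride-stabilised ylide is neutral (no Z/E drift of the enal) and E-selective (C6 trans to the conjugated carbonyl), and alcoholysis then occurs at the more electrophilic non-conjugated carbonyl.

Step 4
Reactants: 8 (2E,4Z)-2-[2-(tert-butoxy)-2-oxoethyl]-6-[(tert-butyldimethylsilyl)oxy]-5-methylhexa-2,4-dienoic acid
Product: 10 tert-butyl (3E,5Z)-7-[(tert-butyldimethylsilyl)oxy]-3-formyl-6-methylhepta-3,5-dienoate, via acid chloride 9 (not isolated)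
Conditions: 1-chloro-N,N,2-trimethylprop-1-en-1-amine, CH2Cl2, 0 °C; then LiAlH(OtBu)3, THF, −78 °C
Reagents that add atoms: none
Why: neutral acid chloride formation (Ghosez reagent) followed by LiAlH(OtBu)3 reduction stops at the aldehyde and leaves the tert-butyl ester, silyl ether and diene geometry intact.

Step 5
Reactants: 11 ethynylmagnesium bromide
Product: 12 benzyl(ethynyl)dimethylsilane
Conditions: BnMe2SiCl, THF, 0 to 23 °C
Reagents that add atoms: benzyl(chloro)dimethylsilane C[Si](C)(Cl)Cc1ccccc1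
Why: simple silylation of the acetylide; the benzyldimethylsilyl group is chosen because fluoride activates it for a later Tamao oxidation.

Step 6
Reactants: 12 benzyl(ethynyl)dimethylsilane; 13 3-methylcyclopent-2-en-1-one; 10 tert-butyl (3E,5Z)-7-[(tert-butyldimethylsilyl)oxy]-3-formyl-6-methylhepta-3,5-dienoate
Product: 16 tert-butyl (3E,5Z)-3-{(R)-[(1S,2S)-2-[1-(benzyldimethylsilyl)ethenyl]-2-methyl-5-oxocyclopentyl](hydroxy)methyl}-7-[(tert-butyldimethylsilyl)oxy]-6-methylhepta-3,5-dienoate, via silylvinyl alane 14 (not isolated), via aluminium enolate 15 (not isolated)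
Conditions: 12, iBu2AlH, hexane, 55 °C; then 13, Cu(OTf)2 (5 mol %), chiral sulfonate-bearing imidazolinium salt (carbene precursor, 6 mol %), THF, −50 °C; then 10, −78 °C, cold quench
Reagents that add atoms: none
Why: carbene–copper-catalysed asymmetric conjugate addition of a 1-silylvinyl alane to the β-substituted cyclopentenone sets C1 (S), and the regiodefined enolate adds to 10 anti to the bulky silylvinyl group through a chair Zimmerman–Traxler transition state of the ring-locked E-enolate, giving the trans, anti aldol (C10 S, C9 R).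

Step 7
Reactants: 16 the aldol above
Product: 17 tert-butyl 2-[(2R,3R)-2-{(R)-[(1S,2S)-2-[1-(benzyldimethylsilyl)ethenyl]-2-methyl-5-oxocyclopentyl](hydroxy)methyl}-3-{(1Z)-3-[(tert-butyldimethylsilyl)oxy]-2-methylprop-1-en-1-yl}oxiran-2-yl]acetate
Conditions: VO(acac)2 (5 mol %), tBuOOH, CH2Cl2, 0 °C
Reagents that add atoms: tert-butyl hydroperoxide CC(C)(C)OO
Why: hydroxyl-directed vanadium-catalysed epoxidation touches only the allylic C7=C8 bond and, because of A(1,2) strain with the C8 side chain, gives the erythro epoxy alcohol, so C8 (and C7 before its inversion) are set from C9.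

Step 8
Reactants: 17 the epoxy alcohol above
Product: 19 O8,O9-isopropylidene ketal of the hydroxy lactone (1S,7S,8R,9R,10S), via hydroxy lactone diol 18 (not isolated)
Conditions: CSA (0.2 equiv), CH2Cl2, 0 °C; then 2-methoxypropene, 0 °C, Et3N quench
Reagents that add atoms: 2-methoxypropene COC(C)=C
Why: acid-triggered opening of the vinyl epoxide at allylic C7 by the tert-butyl ester carbonyl (loss of isobutene) goes with inversion to the γ-lactone bearing the free C8 tertiary alcohol (the known β,γ-epoxy ester to β-hydroxy-γ-lactone cyclisation), and the 8,9-diol is capped at once as the acetonide.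

Step 9
Reactants: 19 the lactone acetonide cyclopentanone above
Product: 22 ring-A ketol with a (1S,10S,11S)-11-hydroxy-11-methyl-12-oxocyclohexane ring A (1S,7S,8R,9R,10S,11S), via lithium dibromo alkoxide 20 (not isolated), via magnesium enolate 21 (not isolated)
Conditions: CH3CHBr2, LiN(iPr)2, THF, −100 °C, then 19; iPrMgCl·LiCl, −95 to −20 °C; then 2-(phenylsulfonyl)-3-phenyloxaziridine, −78 °C; aq. NH4Cl
Reagents that add atoms: 1,1-dibromoethane CC(Br)Br; 2-(phenylsulfonyl)-3-phenyloxaziridine O=S(=O)(N1OC1c1ccccc1)c1ccccc1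
Why: Proposed new method: one-pot insertion of a C(OH)CH3 unit into the C10–C12 bond, in which LiCBr2CH3 adds to the ketone, bromine–magnesium exchange gives a lactone-tolerant magnesium β-oxido carbenoid, the more substituted and more electron-rich C10 migrates to the electrophilic carbenoid carbon with loss of bromide (ring A grows from five to six members and C10 moves from α to β of the ketone), and the regiodefined tetrasubstituted enolate is hydroxylated from the α face, anti to the C9 branch and to Me-15, to set C11 (S); the closest known reactions are the β-oxido carbenoid ring enlargement of ketones with dibromoalkyllithiums (Nozaki–Yamamoto type) and the Davis enolate oxidation, which have not been merged, nor run through a magnesium carbenoid on a lactone-bearing α-branched cyclopentanone.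

Step 10
Reactants: 22 the ring-A ketol above
Product: 23 13,14-didehydro enone of 22
Conditions: IBX, 4-methoxypyridine N-oxide, DMSO, 23 °C
Reagents that add atoms: none
Why: IBX dehydrogenation of the ketone can only form the C13=C14 bond because C11 is quaternary, and it leaves ring A non-enolisable for the later base steps.

Step 11
Reactants: 23 the enone above
Product: 24 (17R)-17-methyl lactone derived from 23
Conditions: LiN(iPr)2 (2.3 equiv), THF, −78 °C; then MeI
Reagents that add atoms: iodomethane CI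
Why: alkylation of the lactone lithium enolate (the tertiary alkoxide forms first) occurs on the face anti to the C9 branch on the adjacent quaternary C8, placing Me-18 cis to O-8 (17R).

Step 12
Reactants: 24 the methylated lactone above
Product: 26 methyl ketone with acetyl on C1 and a free C4 allylic alcohol (1S,7S,8R,9R,10S,11S,17R), via C4 alcohol vinylsilanol 25 (not isolated)
Conditions: Bu4NF, THF, 0 °C; then KHCO3, H2O2 (30 %), MeOH, 23 °C
Reagents that add atoms: hydrogen peroxide OO
Why: fluoride removes the silyl ether and converts the benzylsilane into a silanol, whose Tamao–Fleming oxidation (carbon-to-oxygen migration, then enol to ketone) unveils the C2 methyl ketone without touching the C5=C6 olefin or the enone.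

Step 13
Reactants: 26 the hydroxy methyl ketone above
Product: 27 C4 allylic bromide of 26
Conditions: CBr4, PPh3, CH2Cl2, 0 °C
Reagents that add atoms: tetrabromomethane BrC(Br)(Br)Br
Why: the Appel reaction is selective for the primary allylic alcohol over the hindered tertiary ketol hydroxyl and keeps the Z geometry (SN2 at C4).

Step 14
Reactants: 27 the bromo methyl ketone above
Product: 28 (1S,5Z,7S,8R,9R,10S,11S,17R)-11-hydroxy-8,9-(isopropylidenedioxy)-2,12-dioxobriara-5,13-dien-19,7-olide
Conditions: KN(SiMe3)2 (2.2 equiv), THF (0.002 M, slow addition of 27), −78 to 0 °C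
Reagents that add atoms: none
Why: the methyl ketone is the only enolisable ketone (C1 quaternary, ring A a non-enolisable enone), so its potassium enolate closes the ten-membered ring by intramolecular SN2 alkylation at the (Z)-allylic bromide under high dilution, the Z olefin and the two existing rings pre-organising the chain.

Step 15
Reactants: 28 the macrocyclic diketone above
Product: 29 (1S,2R,5Z,7S,8R,9R,10S,11S,17R)-2,11,12-trihydroxy-8,9-(isopropylidenedioxy)briara-5,13-dien-19,7-olide (C12 epimers)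
Conditions: (S)-2-methyl-CBS-oxazaborolidine (1 equiv), catecholborane, CH2Cl2, −78 to −40 °C
Reagents that add atoms: none
Why: Corey–Bakshi–Shibata reduction differentiates the quaternary C1 from the C3 methylene and gives the 2R alcohol under reagent control; the C12 ketone is reduced too and is restored in the next step.

Step 16
Reactants: 29 the triol above
Product: 30 (1S,2R,5Z,7S,8R,9R,10S,11S,17R)-2,11-dihydroxy-8,9-(isopropylidenedioxy)-12-oxobriara-5,13-dien-19,7-olide
Conditions: MnO2, CH2Cl2, 23 °C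
Reagents that add atoms: none
Why: MnO2 oxidises only the allylic C12 alcohol back to the enone and leaves the saturated C2 alcohol untouched.

Step 17
Reactants: 30 the enone diol acetonide above
Product: 32 (1S,2R,5Z,7S,8S,9R,10S,11S,17R)-2,9-diacetoxy-8,11-dihydroxy-12-oxobriara-5,13-dien-19,7-olide, via tetraol 31 (not isolated)
Conditions: HCl (1 M aq.), THF, 23 °C; then Ac2O, pyridine, DMAP (0.1 equiv), CH2Cl2, 0 to 23 °C
Reagents that add atoms: acetic anhydride CC(=O)OC(C)=O
Why: aqueous acid removes the acetonide, and standard acetylation then esterifies only the two secondary hydroxyls (C2, C9) while the tertiary C8 and C11 hydroxyls stay free.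

**Compound list**

1 | 4-methylfuran-2(5H)-one | CC1=CC(=O)OC1 | starting material
2 | chloromagnesium alkoxide of (2Z)-4-hydroxy-N-methoxy-N,3-dimethylbut-2-enamide | CON(C)C(=O)/C=C(C)\CO[Mg]Cl | intermediate
3 | (2Z)-4-[(tert-butyldimethylsilyl)oxy]-N-methoxy-N,3-dimethylbut-2-enamide | CON(C)C(=O)/C=C(C)\CO[Si](C)(C)C(C)(C)C | intermediate
4 | (2Z)-4-[(tert-butyldimethylsilyl)oxy]-3-methylbut-2-enal | O=C/C=C(C)\CO[Si](C)(C)C(C)(C)C | intermediate
5 | maleic anhydride | O=C1OC(=O)C=C1 | starting material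
6 | 3-(triphenyl-λ5-phosphanylidene)oxolane-2,5-dione | O=C1OC(=O)CC1=P(c1ccccc1)(c1ccccc1)c1ccccc1 | intermediate
7 | (3E)-3-{(2Z)-4-[(tert-butyldimethylsilyl)oxy]-3-methylbut-2-en-1-ylidene}oxolane-2,5-dione | CC(C)(C)[Si](C)(C)OC/C(C)=C\C=C1/CC(=O)OC1=O | intermediate
8 | (2E,4Z)-2-[2-(tert-butoxy)-2-oxoethyl]-6-[(tert-butyldimethylsilyl)oxy]-5-methylhexa-2,4-dienoic acid | CC(C)(C)[Si](C)(C)OC/C(C)=C\C=C(/CC(=O)OC(C)(C)C)C(=O)O | intermediate
9 | tert-butyl (3E,5Z)-7-[(tert-butyldimethylsilyl)oxy]-3-(chlorocarbonyl)-6-methylhepta-3,5-dienoate | CC(C)(C)[Si](C)(C)OC/C(C)=C\C=C(/CC(=O)OC(C)(C)C)C(Cl)=O | intermediate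
10 | tert-butyl (3E,5Z)-7-[(tert-butyldimethylsilyl)oxy]-3-formyl-6-methylhepta-3,5-dienoate | CC(C)(C)[Si](C)(C)OC/C(C)=C\C=C(/CC(=O)OC(C)(C)C)C=O | intermediate
11 | ethynylmagnesium bromide | C#C[Mg]Br | starting material
12 | benzyl(ethynyl)dimethylsilane | C#C[Si](C)(C)Cc1ccccc1 | intermediate
13 | 3-methylcyclopent-2-en-1-one | CC1=CC(=O)CC1 | starting material
14 | [1-(benzyldimethylsilyl)ethenyl]bis(2-methylpropyl)alumane | C=C([Si](C)(C)Cc1ccccc1)[Al](CC(C)C)CC(C)C | intermediate
15 | diisobutylaluminium enolate of (3S)-3-[1-(benzyldimethylsilyl)ethenyl]-3-methylcyclopentanone (enolate towards C2) | C=C([Si](C)(C)Cc1ccccc1)[C@@]1(C)CCC(O[Al](CC(C)C)CC(C)C)=C1 | intermediate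
16 | tert-butyl (3E,5Z)-3-{(R)-[(1S,2S)-2-[1-(benzyldimethylsilyl)ethenyl]-2-methyl-5-oxocyclopentyl](hydroxy)methyl}-7-[(tert-butyldimethylsilyl)oxy]-6-methylhepta-3,5-dienoate (briarane labels 1S,9R,10S) | O[C@@H](/C(CC(=O)OC(C)(C)C)=C/C=C(C)\CO[Si](C)(C)C(C)(C)C)[C@@H]1[C@](C)(CCC1=O)C(=C)[Si](C)(C)Cc1ccccc1 | intermediate
17 | tert-butyl 2-[(2R,3R)-2-{(R)-[(1S,2S)-2-[1-(benzyldimethylsilyl)ethenyl]-2-methyl-5-oxocyclopentyl](hydroxy)methyl}-3-{(1Z)-3-[(tert-butyldimethylsilyl)oxy]-2-methylprop-1-en-1-yl}oxiran-2-yl]acetate (7R,8R,9R) | O[C@@H]([C@@]3(CC(=O)OC(C)(C)C)O[C@@H]3/C=C(C)\CO[Si](C)(C)C(C)(C)C)[C@@H]1[C@](C)(CCC1=O)C(=C)[Si](C)(C)Cc1ccccc1 | intermediate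
18 | (4R,5S)-4-hydroxy-4-{(R)-[(1S,2S)-2-[1-(benzyldimethylsilyl)ethenyl]-2-methyl-5-oxocyclopentyl](hydroxy)methyl}-5-{(1Z)-3-[(tert-butyldimethylsilyl)oxy]-2-methylprop-1-en-1-yl}oxolan-2-one (7S,8R,9R) | O[C@@H]([C@]3(O)CC(=O)O[C@H]3/C=C(C)\CO[Si](C)(C)C(C)(C)C)[C@@H]1[C@](C)(CCC1=O)C(=C)[Si](C)(C)Cc1ccccc1 | intermediate
19 | O8,O9-isopropylidene ketal of 18 (spiro 2,2-dimethyl-1,3-dioxolane on lactone C4; 1S,7S,8R,9R,10S) | CC4(C)O[C@@H]([C@]3(O4)CC(=O)O[C@H]3/C=C(C)\CO[Si](C)(C)C(C)(C)C)[C@@H]1[C@](C)(CCC1=O)C(=C)[Si](C)(C)Cc1ccccc1 | intermediate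
20 | lithium alkoxide of the (12S)-12-(1,1-dibromoethyl) carbinol formed from 19 | CC4(C)O[C@@H]([C@]3(O4)CC(=O)O[C@H]3/C=C(C)\CO[Si](C)(C)C(C)(C)C)[C@@H]1[C@](C)(CC[C@@]1(O[Li])C(C)(Br)Br)C(=C)[Si](C)(C)Cc1ccccc1 | intermediate
21 | chloromagnesium C11=C12 enolate of the ring-enlarged 11-methyl ketone (ring A six-membered) | CC4(C)O[C@@H]([C@]3(O4)CC(=O)O[C@H]3/C=C(C)\CO[Si](C)(C)C(C)(C)C)[C@@H]1[C@](C)(CCC(O[Mg]Cl)=C1C)C(=C)[Si](C)(C)Cc1ccccc1 | intermediate
22 | ring-A ketol: 19 with ring A enlarged to (1S,10S,11S)-11-hydroxy-11-methyl-12-oxocyclohexane (1S,7S,8R,9R,10S,11S) | CC4(C)O[C@@H]([C@]3(O4)CC(=O)O[C@H]3/C=C(C)\CO[Si](C)(C)C(C)(C)C)[C@@H]1[C@](C)(CCC(=O)[C@@]1(C)O)C(=C)[Si](C)(C)Cc1ccccc1 | intermediate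
23 | 13,14-didehydro enone of 22 (6-hydroxy-6-methylcyclohex-2-enone ring A) | CC4(C)O[C@@H]([C@]3(O4)CC(=O)O[C@H]3/C=C(C)\CO[Si](C)(C)C(C)(C)C)[C@@H]1[C@](C)(C=CC(=O)[C@@]1(C)O)C(=C)[Si](C)(C)Cc1ccccc1 | intermediate
24 | (17R)-17-methyl lactone derived from 23 (1S,7S,8R,9R,10S,11S,17R) | CC4(C)O[C@@H]([C@]3(O4)[C@@H](C)C(=O)O[C@H]3/C=C(C)\CO[Si](C)(C)C(C)(C)C)[C@@H]1[C@](C)(C=CC(=O)[C@@]1(C)O)C(=C)[Si](C)(C)Cc1ccccc1 | intermediate
25 | C4 alcohol of 24 carrying a 1-[hydroxy(dimethyl)silyl]ethenyl group on C1 | CC4(C)O[C@@H]([C@]3(O4)[C@@H](C)C(=O)O[C@H]3/C=C(C)\CO)[C@@H]1[C@](C)(C=CC(=O)[C@@]1(C)O)C(=C)[Si](C)(C)O | intermediate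
26 | methyl ketone (acetyl on C1) with free C4 allylic alcohol (1S,7S,8R,9R,10S,11S,17R) | CC4(C)O[C@@H]([C@]3(O4)[C@@H](C)C(=O)O[C@H]3/C=C(C)\CO)[C@@H]1[C@](C)(C=CC(=O)[C@@]1(C)O)C(C)=O | intermediate
27 | C4 (Z)-allylic bromide of 26 | CC4(C)O[C@@H]([C@]3(O4)[C@@H](C)C(=O)O[C@H]3/C=C(C)\CBr)[C@@H]1[C@](C)(C=CC(=O)[C@@]1(C)O)C(C)=O | intermediate
28 | (1S,5Z,7S,8R,9R,10S,11S,17R)-11-hydroxy-8,9-(isopropylidenedioxy)-2,12-dioxobriara-5,13-dien-19,7-olide | CC3(C)O[C@@H]1[C@@H]2[C@](C)(C=CC(=O)[C@@]2(C)O)C(=O)CC/C(C)=C\[C@@H]2OC(=O)[C@H](C)[C@]21O3 | intermediate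
29 | (1S,2R,5Z,7S,8R,9R,10S,11S,17R)-2,11,12-trihydroxy-8,9-(isopropylidenedioxy)briara-5,13-dien-19,7-olide (C12 epimers) | CC3(C)O[C@@H]1[C@@H]2[C@](C)(C=CC(O)[C@@]2(C)O)[C@H](O)CC/C(C)=C\[C@@H]2OC(=O)[C@H](C)[C@]21O3 | intermediate
30 | (1S,2R,5Z,7S,8R,9R,10S,11S,17R)-2,11-dihydroxy-8,9-(isopropylidenedioxy)-12-oxobriara-5,13-dien-19,7-olide | CC3(C)O[C@@H]1[C@@H]2[C@](C)(C=CC(=O)[C@@]2(C)O)[C@H](O)CC/C(C)=C\[C@@H]2OC(=O)[C@H](C)[C@]21O3 | intermediate
31 | (1S,2R,5Z,7S,8R,9R,10S,11S,17R)-2,8,9,11-tetrahydroxy-12-oxobriara-5,13-dien-19,7-olide | O[C@@H]1[C@@H]2[C@](C)(C=CC(=O)[C@@]2(C)O)[C@H](O)CC/C(C)=C\[C@@H]2OC(=O)[C@H](C)[C@]21O | intermediate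
32 | (1S,2R,5Z,7S,8S,9R,10S,11S,17R)-2,9-diacetoxy-8,11-dihydroxy-12-oxobriara-5,13-dien-19,7-olide | CC(=O)O[C@@H]1[C@@H]2[C@](C)(C=CC(=O)[C@@]2(C)O)[C@H](OC(C)=O)CC/C(C)=C\[C@@H]2OC(=O)[C@H](C)[C@]21O | target

**Step count and risks**

Total step count: 17. Longest linear sequence: 16 steps (steps 1–4 and 6–17; step 5 is a one-step side branch).

The three steps most likely to fail:

Step 9, the proposed carbenoid ring expansion with in-flask hydroxylation. The risks are enolisation of the hindered cyclopentanone by the carbenoid, migration of C13 instead of C10, and attack of the Grignard reagent on the lactone. The fallback uses known chemistry and sets out from 19. Lithiated 1-chloroethyl 4-methylphenyl sulfoxide (LiN(iPr)2, THF, −78 °C) is added to 19 and the β-hydroxy α-chloro sulfoxide adduct F2 is isolated. Sulfoxide–magnesium exchange on F2 (tBuMgCl, then iPrMgCl, −78 to 0 °C) triggers the established magnesium β-oxido carbenoid ring enlargement, and the enolate is trapped with Me3SiCl to give the isolable ring-enlarged trimethylsilyl enol ether F3. Rubottom oxidation of F3 (dimethyldioxirane, acetone, −78 °C; then citric acid, MeOH), again from the α face, comes back to the route at 22.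

Step 14, closure of the ten-membered ring through a potassium enolate. The risks are oligomerisation, O-alkylation and base damage to the lactone. The fallback sets out from 27 and forms the same bond from a neutral, preformed nucleophile. Compound 27 is silylated (Me3SiOTf, Et3N, CH2Cl2, −78 °C) to the bis-silylated 2-(trimethylsilyloxy)alkene F4, in which the C11 hydroxyl is also a trimethylsilyl ether. F4 is then added slowly to tris(dimethylamino)sulfonium difluorotrimethylsilicate in THF at high dilution, so that the fluoride-released enolate alkylates the allylic bromide as it forms (Kuwajima–Noyori enol silane alkylation) and the C11 silyl ether is cleaved by the same fluoride. This returns to the route at 28.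

Step 6, the one-flask conjugate addition and aldol. The risks are a sluggish aluminium enolate towards the α-branched dienal and a modest anti to syn ratio at C9. The fallback sets out from 12, 13 and 10 and separates the two events. The copper-catalysed conjugate addition of the alane from 12 to 13 is run alone and quenched with Me3SiCl, giving the isolable regiodefined (S)-benzyl(dimethyl){1-[1-methyl-3-(trimethylsilyloxy)cyclopent-2-en-1-yl]ethenyl}silane F1. F1 is cleaved with MeLi (THF, 0 °C) to the lithium enolate, which is exchanged with ZnCl2 to the zinc enolate and treated with 10 at −78 °C (Noyori-type enolate regeneration and aldol). This comes back to the route at 16.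

Further compounds
F1 | step 6 | (S)-benzyl(dimethyl){1-[1-methyl-3-(trimethylsilyloxy)cyclopent-2-en-1-yl]ethenyl}silane | C=C([Si](C)(C)Cc1ccccc1)[C@@]1(C)CCC(O[Si](C)(C)C)=C1
F2 | step 9 | C12 adduct of 19 with 1-chloroethyl 4-methylphenyl sulfoxide (12-hydroxy-12-[1-chloro-1-(4-methylphenylsulfinyl)ethyl] cyclopentane; mixture at the new side-chain centres) | CC4(C)O[C@@H]([C@]3(O4)CC(=O)O[C@H]3/C=C(C)\CO[Si](C)(C)C(C)(C)C)[C@@H]1[C@](C)(CC[C@@]1(O)C(C)(Cl)S(=O)c1ccc(C)cc1)C(=C)[Si](C)(C)Cc1ccccc1
F3 | step 9 | trimethylsilyl enol ether (C11=C12) of the ring-enlarged 11-methylcyclohexanone | CC4(C)O[C@@H]([C@]3(O4)CC(=O)O[C@H]3/C=C(C)\CO[Si](C)(C)C(C)(C)C)[C@@H]1[C@](C)(CCC(O[Si](C)(C)C)=C1C)C(=C)[Si](C)(C)Cc1ccccc1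
F4 | step 14 | bis-silylated 27: 2-(trimethylsilyloxy)alkene at C2=C3 and C11 trimethylsilyl ether | CC4(C)O[C@@H]([C@]3(O4)[C@@H](C)C(=O)O[C@H]3/C=C(C)\CBr)[C@@H]1[C@](C)(C=CC(=O)[C@@]1(C)O[Si](C)(C)C)C(=C)O[Si](C)(C)C
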